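The route rests on disconnecting the aryl ether bond between the vanillate oxygen and side-chain C1 (chain numbered from the OCH2 carbon C1 to the CMe2 carbon C7). The key step exploits the 1-aryloxy-2-oxygenated pattern, the phenolic oxygen of the benzene ring on C1 next to stereocentre C2: under (S,S)-Co(salen)OC(CF3)3 (trivalent cobalt), methyl vanillate opens only the (R)-enantiomer of a racemic 2-alkenyl oxirane at its CH2 carbon, forming the O–C1 bond and setting C2 as the (R)-carbinol; no ring is closed. The precursor is a vinyl epoxide with C5 as a silyl ether. Mesylate displacement by a masked hydroperoxide inverts C2; late oxidation reveals the C5 ketone.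

Key step: step 5

Remarks on the chemistry (assumptions):
- The target is the (2S)-hydroperoxide (CIP order at C2: OOH > CH2OAr > C3 > H). The (2R)-carbinol from step 5 has the same priority order, so one inversion (step 8) delivers it.
- C5 (the silyloxy carbon) is carried as both epimers from step 1 to step 9; they converge on the ketone in step 10.
- salen = dianion of N,N′-bis(3,5-di-tert-butylsalicylidene)cyclohexane-1,2-diamine. The catalyst is made beforehand from the divalent-cobalt complex (S,S)-Co(salen), (CF3)3COH and air.
- The (S,S) antipode is assumed to be the one matched to (R)-configured, alkenyl-substituted terminal oxiranes. This is to be confirmed on the first run by MTPA ester analysis of the step 5 product, and the other antipode taken if it proves reversed.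
- All peroxides are to be handled in solution, cold and behind a shield; the hydroperoxide reagent of step 7 is never concentrated to dryness.

Step 1
Reactants: 1 3-methylbut-2-enal; 2 2,3-dibromoprop-1-ene
Product: 4 2-bromo-6-methylhepta-1,5-dien-4-ol (racemic), via 2-bromoallylindium dibromide 3 (not isolated)
Conditions: In powder, THF/H2O (1:1), rt
Reagents that add atoms: none
Why: Barbier allylation, in which the allylindium formed from the allylic C–Br bond (the vinylic bromide is inert) adds 1,2 to the enal carbonyl under neutral aqueous conditions that spare the acid-sensitive allylic alcohol; the carbinol is racemic, which is harmless because this carbon ends as the C5 ketone.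

Step 2
Reactants: 4 2-bromo-6-methylhepta-1,5-dien-4-ol
Product: 5 tert-butyl[(2-bromo-6-methylhepta-1,5-dien-4-yl)oxy]dimethylsilane (racemic)
Conditions: TBSCl, imidazole, DMF, 0 °C → rt
Reagents that add atoms: tert-butyldimethylsilyl chloride, CC(C)(C)[Si](C)(C)Cl
Why: Imidazole-promoted silylation of a secondary alcohol; the TBS ether is chosen because it should withstand the organolithium, ylide, cobalt, sulfonylation and caesium peroxide steps and later leave with fluoride without acid.

Step 3
Reactants: 5 tert-butyl[(2-bromo-6-methylhepta-1,5-dien-4-yl)oxy]dimethylsilane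
Product: 8 4-[(tert-butyldimethylsilyl)oxy]-6-methyl-2-methylidenehept-5-enal (racemic), via vinyllithium 6 (not isolated), via lithium hemiaminal alkoxide 7 (not isolated)
Conditions: t-BuLi (2.1 equiv), Et2O, −78 °C; then DMF, −78 → 0 °C; aq NH4Cl
Reagents that add atoms: N,N-dimethylformamide, CN(C)C=O
Why: Bromine–lithium exchange of a vinyl bromide with two equivalents of t-BuLi followed by formylation with DMF (Bouveault-type aldehyde synthesis); ether at −78 °C should keep the vinyllithium from a 1,4 oxygen-to-carbon silyl shift before it is trapped.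

Step 4
Reactants: 8 4-[(tert-butyldimethylsilyl)oxy]-6-methyl-2-methylidenehept-5-enal
Product: 9 tert-butyldimethyl{[2-methyl-6-(oxiran-2-yl)hepta-2,6-dien-4-yl]oxy}silane (racemic at the oxirane carbon and both C4 epimers)
Conditions: Me3SI, n-BuLi, THF, −10 °C; then 8, −10 °C → rt
Reagents that add atoms: trimethylsulfonium iodide, C[S+](C)C.[I-]
Why: Corey–Chaykovsky epoxidation, in which the unstabilised sulfonium methylide adds to the aldehyde carbonyl faster than to the enal terminus and the betaine closes to the oxirane, giving the 2-alkenyl oxirane without stereocontrol at the new carbon, as the resolution requires.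

Step 5
Reactants: 9 tert-butyldimethyl{[2-methyl-6-(oxiran-2-yl)hepta-2,6-dien-4-yl]oxy}silane (racemate, 2.2 equiv); 10 methyl vanillate (methyl 4-hydroxy-3-methoxybenzoate, 1.0 equiv)
Product: 11 methyl 4-{[(2R)-5-[(tert-butyldimethylsilyl)oxy]-2-hydroxy-7-methyl-3-methylideneoct-6-en-1-yl]oxy}-3-methoxybenzoate (both C5 epimers)
Conditions: (S,S)-Co(salen)OC(CF3)3 (4 mol %, trivalent cobalt), 3 Å MS, t-BuOMe, −15 → 4 °C
Reagents that add atoms: none
Why: Kinetic resolution by enantioselective epoxide opening, in which one trivalent cobalt centre binds the oxirane oxygen as a Lewis acid and a second, cobalt-bound vanillate oxygen attacks the unsubstituted CH2 carbon in a bimetallic SN2 transition state, so the C2–O bond stays intact and the (R)-oxirane becomes the (2R)-carbinol. The closest known reaction type is the Co(salen)-catalysed phenolic kinetic resolution of terminal epoxides, whose hydrolytic counterpart is established for vinyl oxiranes. No ring is closed. No stereocentre is made from a prochiral atom: C2 is selected from the racemate by the catalyst antipode, while the remote C5 silyloxy centre should not interfere and remains as both epimers. The step needs enantiomer selection, attack at C1 and not at the allylic C2 or the methylidene terminus, and tolerance of the ester and silyl ether; these are secured by the unhindered CH2 next to a C2 flanked by the 1,1-disubstituted alkene, by the absence of any allyl–metal pathway, and by neutral conditions with the phenol as limiting reagent. The mismatched (S)-oxirane half of the racemate does not react, is left behind and is separated by chromatography.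

Step 6
Reactants: 11 methyl 4-{[(2R)-5-[(tert-butyldimethylsilyl)oxy]-2-hydroxy-7-methyl-3-methylideneoct-6-en-1-yl]oxy}-3-methoxybenzoate
Product: 12 methyl 4-{[(2R)-5-[(tert-butyldimethylsilyl)oxy]-2-(methanesulfonyloxy)-7-methyl-3-methylideneoct-6-en-1-yl]oxy}-3-methoxybenzoate (both C5 epimers)
Conditions: Ms2O, Et3N, CH2Cl2, −20 → 0 °C; used without storage
Reagents that add atoms: methanesulfonic anhydride, CS(=O)(=O)OS(C)(=O)=O
Why: O-sulfonylation of the secondary allylic alcohol with retention at C2; the anhydride is used so that no chloride is present to attack the allylic sulfonate, whose ionisation is in any case disfavoured by the neighbouring aryloxymethyl group.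

Step 7
Reactants: 13 2,3-dimethylbut-2-ene
Product: 14 2-hydroperoxy-2-methoxypropane (2-methoxyprop-2-yl hydroperoxide)
Conditions: O3, MeOH/CH2Cl2, −78 °C; N2 purge; kept and used as a cold solution
Reagents that add atoms: ozone, [O-][O+]=O; methanol, CO
Why: Ozonolysis of a tetrasubstituted alkene in methanol, in which Criegee cleavage gives acetone and acetone carbonyl oxide and methanol traps the latter as the α-methoxy hydroperoxide.

Step 8
Reactants: 12 methyl 4-{[(2R)-5-[(tert-butyldimethylsilyl)oxy]-2-(methanesulfonyloxy)-7-methyl-3-methylideneoct-6-en-1-yl]oxy}-3-methoxybenzoate; 14 2-hydroperoxy-2-methoxypropane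
Product: 16 methyl 4-{[(2S)-5-[(tert-butyldimethylsilyl)oxy]-2-[(2-methoxypropan-2-yl)peroxy]-7-methyl-3-methylideneoct-6-en-1-yl]oxy}-3-methoxybenzoate (both C5 epimers), via caesium 2-methoxypropan-2-yl peroxide 15 (not isolated)
Conditions: 14 (2.0 equiv), CsOH·H2O (1.5 equiv), DMF, 0 °C; then 12, 0 °C → rt
Reagents that add atoms: none
Why: SN2 displacement of a secondary methanesulfonate by a peroxide anion (a weakly basic α-effect nucleophile) in a dipolar aprotic solvent, which inverts C2 from R to S; the perketal masks the new O–O–H group, and the hydroperoxide kept in excess over CsOH leaves no free hydroxide to attack the methyl ester.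

Step 9
Reactants: 16 methyl 4-{[(2S)-5-[(tert-butyldimethylsilyl)oxy]-2-[(2-methoxypropan-2-yl)peroxy]-7-methyl-3-methylideneoct-6-en-1-yl]oxy}-3-methoxybenzoate
Product: 17 methyl 4-{[(2S)-5-hydroxy-2-[(2-methoxypropan-2-yl)peroxy]-7-methyl-3-methylideneoct-6-en-1-yl]oxy}-3-methoxybenzoate (both C5 epimers)
Conditions: Bu4NF, AcOH (1:1), THF, 0 °C → rt
Reagents that add atoms: none
Why: Fluoride-induced silyl ether cleavage driven by Si–F bond formation; the acetic acid buffer should keep the medium from becoming basic enough to fragment the dialkyl peroxide (Kornblum–DeLaMare pathway) or to disturb C2.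

Step 10
Reactants: 17 methyl 4-{[(2S)-5-hydroxy-2-[(2-methoxypropan-2-yl)peroxy]-7-methyl-3-methylideneoct-6-en-1-yl]oxy}-3-methoxybenzoate
Product: 18 methyl 3-methoxy-4-{[(2S)-2-[(2-methoxypropan-2-yl)peroxy]-7-methyl-3-methylidene-5-oxooct-6-en-1-yl]oxy}benzoate
Conditions: Dess–Martin periodinane, NaHCO3, CH2Cl2, 0 °C → rt
Reagents that add atoms: none
Why: Dess–Martin oxidation of the secondary allylic alcohol under bicarbonate buffer, a neutral method that should give the β,γ-unsaturated ketone without moving the C3 methylidene double bond into conjugation and without touching the peroxyketal; both C5 epimers converge on one ketone.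

Step 11
Reactants: 18 methyl 3-methoxy-4-{[(2S)-2-[(2-methoxypropan-2-yl)peroxy]-7-methyl-3-methylidene-5-oxooct-6-en-1-yl]oxy}benzoate
Product: 19 methyl 4-{[(2S)-2-hydroperoxy-7-methyl-3-methylidene-5-oxooct-6-en-1-yl]oxy}-3-methoxybenzoate (CNP0338697.1)
Conditions: AcOH/THF/H2O (4:2:1), rt
Reagents that add atoms: none
Why: Mild acid hydrolysis of the mixed peroxyketal, which should release the hydroperoxide with acetone and methanol while the O–O bond, the C2 configuration and the skipped enone are left alone by this weak acid.

Compound list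
1 | 3-methylbut-2-enal | CC(C)=CC=O | starting material
2 | 2,3-dibromoprop-1-ene | C=C(Br)CBr | starting material
3 | 2-bromoallylindium dibromide (simplest formulation of the allylindium reagent) | C=C(Br)C[In](Br)Br | intermediate (not isolated)
4 | 2-bromo-6-methylhepta-1,5-dien-4-ol (racemic) | C=C(Br)CC(O)C=C(C)C | intermediate
5 | tert-butyl[(2-bromo-6-methylhepta-1,5-dien-4-yl)oxy]dimethylsilane (racemic) | C=C(Br)CC(O[Si](C)(C)C(C)(C)C)C=C(C)C | intermediate
6 | {4-[(tert-butyldimethylsilyl)oxy]-6-methylhepta-1,5-dien-2-yl}lithium | [Li]C(=C)CC(O[Si](C)(C)C(C)(C)C)C=C(C)C | intermediate (not isolated)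
7 | lithium 4-[(tert-butyldimethylsilyl)oxy]-1-(dimethylamino)-6-methyl-2-methylidenehept-5-en-1-olate | C=C(CC(O[Si](C)(C)C(C)(C)C)C=C(C)C)C(O[Li])N(C)C | intermediate (not isolated)
8 | 4-[(tert-butyldimethylsilyl)oxy]-6-methyl-2-methylidenehept-5-enal (racemic) | C=C(C=O)CC(O[Si](C)(C)C(C)(C)C)C=C(C)C | intermediate
9 | tert-butyldimethyl{[2-methyl-6-(oxiran-2-yl)hepta-2,6-dien-4-yl]oxy}silane, racemic at the oxirane carbon and both C4 epimers (the (R)-oxirane half consumed in step 5 is C=C(CC(O[Si](C)(C)C(C)(C)C)C=C(C)C)[C@H]1OC1) | C=C(CC(O[Si](C)(C)C(C)(C)C)C=C(C)C)C1CO1 | intermediate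
10 | methyl vanillate (methyl 4-hydroxy-3-methoxybenzoate) | COC(=O)c1ccc(O)c(OC)c1 | starting material
11 | methyl 4-{[(2R)-5-[(tert-butyldimethylsilyl)oxy]-2-hydroxy-7-methyl-3-methylideneoct-6-en-1-yl]oxy}-3-methoxybenzoate (both C5 epimers) | C=C(CC(O[Si](C)(C)C(C)(C)C)C=C(C)C)[C@H](COc1ccc(C(=O)OC)cc1OC)O | intermediate
12 | methyl 4-{[(2R)-5-[(tert-butyldimethylsilyl)oxy]-2-(methanesulfonyloxy)-7-methyl-3-methylideneoct-6-en-1-yl]oxy}-3-methoxybenzoate (both C5 epimers) | C=C(CC(O[Si](C)(C)C(C)(C)C)C=C(C)C)[C@H](COc1ccc(C(=O)OC)cc1OC)OS(C)(=O)=O | intermediate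
13 | 2,3-dimethylbut-2-ene | CC(C)=C(C)C | starting material
14 | 2-hydroperoxy-2-methoxypropane | COC(C)(C)OO | intermediate (reagent made in step 7)
15 | caesium 2-methoxypropan-2-yl peroxide | COC(C)(C)O[O-].[Cs+] | intermediate (not isolated)
16 | methyl 4-{[(2S)-5-[(tert-butyldimethylsilyl)oxy]-2-[(2-methoxypropan-2-yl)peroxy]-7-methyl-3-methylideneoct-6-en-1-yl]oxy}-3-methoxybenzoate (both C5 epimers) | C=C(CC(O[Si](C)(C)C(C)(C)C)C=C(C)C)[C@@H](COc1ccc(C(=O)OC)cc1OC)OOC(C)(C)OC | intermediate
17 | methyl 4-{[(2S)-5-hydroxy-2-[(2-methoxypropan-2-yl)peroxy]-7-methyl-3-methylideneoct-6-en-1-yl]oxy}-3-methoxybenzoate (both C5 epimers) | C=C(CC(O)C=C(C)C)[C@@H](COc1ccc(C(=O)OC)cc1OC)OOC(C)(C)OC | intermediate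
18 | methyl 3-methoxy-4-{[(2S)-2-[(2-methoxypropan-2-yl)peroxy]-7-methyl-3-methylidene-5-oxooct-6-en-1-yl]oxy}benzoate | C=C(CC(=O)C=C(C)C)[C@@H](COc1ccc(C(=O)OC)cc1OC)OOC(C)(C)OC | intermediate
19 | methyl 4-{[(2S)-2-hydroperoxy-7-methyl-3-methylidene-5-oxooct-6-en-1-yl]oxy}-3-methoxybenzoate | C=C(CC(=O)C=C(C)C)[C@@H](COc1ccc(C(=O)OC)cc1OC)OO | target

Total step count: 11.
Longest linear sequence: 10 steps (from 1 and 2 through steps 1–6 and 8–11 to 19); step 7 is a one-step side branch that supplies reagent 14.

Steps most likely to fail

Step 8. Attack of the bulky peroxide anion at the methylidene terminus with allylic transposition, or base-induced elimination toward C1, may outrun direct substitution at the hindered allylic C2. The fallback sets out from 12 and uses hydrogen peroxide itself as a smaller nucleophile (50 % H2O2 in large excess, KOH, MeOH, 0 °C; the classical alkaline perhydrolysis of secondary methanesulfonates, which also inverts). This should give methyl 4-{[(2S)-5-[(tert-butyldimethylsilyl)oxy]-2-hydroperoxy-7-methyl-3-methylideneoct-6-en-1-yl]oxy}-3-methoxybenzoate F1. The free hydroperoxide is then capped with 2-methoxypropene and catalytic pyridinium p-toluenesulfonate in CH2Cl2 at 0 °C, which returns the sequence to 16.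

Step 5. The catalyst may discriminate poorly between the oxirane enantiomers when the substituent is a 1,1-disubstituted alkenyl group, or the ester-deactivated, ortho-substituted phenol may open the oxirane so slowly that background attack at the allylic carbon erodes regio- and enantioselectivity. The fallback sets out from 9 and resolves it with water instead of the phenol: the antipodal acetate complex (R,R)-Co(salen)OAc (trivalent cobalt, 0.5–1 mol %) with H2O (0.55 equiv) in THF at 0 °C → rt should hydrolyse the (S)-oxirane to (2S)-5-[(tert-butyldimethylsilyl)oxy]-7-methyl-3-methylideneoct-6-ene-1,2-diol F3 and leave tert-butyldimethyl({2-methyl-6-[(2R)-oxiran-2-yl]hepta-2,6-dien-4-yl}oxy)silane F2. F2 is separated and opened at its CH2 carbon by 10 without a chiral catalyst (CsF, DMF, 60 °C; phenoxide SN2 opening with retention at C2), which returns to 11.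

Step 3. The silyl group may migrate from oxygen to the lithiated carbon (1,4 shift), the vinyllithium may be protonated before formylation, or the 2-substituted acrolein may oligomerise on work-up. The fallback sets out from 5 and avoids the organolithium altogether: palladium-catalysed methoxycarbonylation of the vinyl bromide (Pd(OAc)2, PPh3, CO (1 atm), MeOH, Et3N, DMF, 60 °C) should give methyl 4-[(tert-butyldimethylsilyl)oxy]-6-methyl-2-methylidenehept-5-enoate F4. Reduction with i-Bu2AlH (CH2Cl2, −78 °C) gives 4-[(tert-butyldimethylsilyl)oxy]-6-methyl-2-methylidenehept-5-en-1-ol F5, and oxidation of this allylic alcohol with MnO2 (CH2Cl2, rt) rejoins the route at 8.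

Further compounds
F1 | step 8 | methyl 4-{[(2S)-5-[(tert-butyldimethylsilyl)oxy]-2-hydroperoxy-7-methyl-3-methylideneoct-6-en-1-yl]oxy}-3-methoxybenzoate (both C5 epimers) | C=C(CC(O[Si](C)(C)C(C)(C)C)C=C(C)C)[C@@H](COc1ccc(C(=O)OC)cc1OC)OO
F2 | step 5 | tert-butyldimethyl({2-methyl-6-[(2R)-oxiran-2-yl]hepta-2,6-dien-4-yl}oxy)silane (both C4 epimers) | C=C(CC(O[Si](C)(C)C(C)(C)C)C=C(C)C)[C@H]1OC1
F3 | step 5 | (2S)-5-[(tert-butyldimethylsilyl)oxy]-7-methyl-3-methylideneoct-6-ene-1,2-diol (both C5 epimers) | C=C(CC(O[Si](C)(C)C(C)(C)C)C=C(C)C)[C@@H](CO)O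
F4 | step 3 | methyl 4-[(tert-butyldimethylsilyl)oxy]-6-methyl-2-methylidenehept-5-enoate (racemic) | C=C(C(=O)OC)CC(O[Si](C)(C)C(C)(C)C)C=C(C)C
F5 | step 3 | 4-[(tert-butyldimethylsilyl)oxy]-6-methyl-2-methylidenehept-5-en-1-ol (racemic) | C=C(CO)CC(O[Si](C)(C)C(C)(C)C)C=C(C)C
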